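**Plan**

- Numbering follows the isoflavan skeleton: O1, C2, C3, C4 and C4a–C8a in rings C and A, C1'–C6' in ring B.
- Retrosynthesis: O1–C2 is cut first (Mitsunobu etherification), then C2–C3 (one-carbon homologation of a C3 boronic ester), then C3–C1' and C4–C4a together.
- Enabling feature: C3 and C4 are a two-carbon bridge between C1' of ring B and C4a of ring A, with the only stereocentre (C3) at the ring B end. This is a vinyl group that has taken up two different aryl groups, with boron on C3 marking the place of C2.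
- Forward: ring B boronic ester 7 (from 4-bromoresorcinol by Claisen rearrangement) and ring A triflate 18 (from resorcinol by two directed metalations) are joined across vinyllithium. Homologation and oxidation, MOM removal, closure of the pyran ring C (the only ring formed) and desilylation follow.
- Stereochemistry: C3 is set by the chiral bisphosphine on palladium in the coupling, is carried through the homologation with retention and is not touched afterwards.

Key step: step 12

Assumption: the (Sp,Sp) ligand is taken to give the (R)-boronate 22; if the sense of induction is the opposite, the enantiomeric ligand is used and nothing else changes.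

Remark: ring B carries silyl ethers and ring A carries MOM ethers. The MOM groups direct both metalations, cannot migrate between the neighbouring oxygens of the catechol-type phenol 17, and come off before ring closure, so the last step is a fluoride deprotection.

**Step 1**
Reactants: 1 4-bromoresorcinol; 2 prenyl bromide
Product: 3 2-bromo-5-[(3-methylbut-2-en-1-yl)oxy]phenol
Conditions: K2CO3 (1.0 equiv), acetone, rt
Reagents that add atoms: none
Why: Williamson etherification; the hydroxyl para to bromine is the less hindered one and is not hydrogen-bonded to the halogen, so mono-alkylation should favour it, and the regioisomer and the bis-ether are removed by chromatography.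

**Step 2**
Reactants: 3 2-bromo-5-[(3-methylbut-2-en-1-yl)oxy]phenol
Product: 5 4-bromo-6-(2-methylbut-3-en-2-yl)benzene-1,3-diol, via ortho-dienone 4 (not isolated)
Conditions: PhNEt2, 190 °C, sealed tube, argon
Reagents that add atoms: none
Why: Aromatic Claisen rearrangement; the [3,3] shift delivers the dimethyl-substituted allyl terminus to C5' (the other ortho site lies between two oxygens and the para site carries bromine) and dienone 4 tautomerises to the phenol.

**Step 3**
Reactants: 5 4-bromo-6-(2-methylbut-3-en-2-yl)benzene-1,3-diol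
Product: 6 1-bromo-2,4-bis(tert-butyldimethylsilyloxy)-5-(2-methylbut-3-en-2-yl)benzene
Conditions: TBSOTf, 2,6-lutidine, CH2Cl2, 0 °C
Reagents that add atoms: tert-butyldimethylsilyl trifluoromethanesulfonate (TBSOTf), CC(C)(C)[Si](C)(C)OS(=O)(=O)C(F)(F)F
Why: O-silylation; the silyl triflate is reactive enough for the hydroxyl beside the quaternary carbon, and aryl silyl ethers should survive organolithium reagents and dilute acid and leave with fluoride at the end.

**Step 4**
Reactants: 6 1-bromo-2,4-bis(tert-butyldimethylsilyloxy)-5-(2-methylbut-3-en-2-yl)benzene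
Product: 7 2-[2,4-bis(tert-butyldimethylsilyloxy)-5-(2-methylbut-3-en-2-yl)phenyl]-4,4,5,5-tetramethyl-1,3,2-dioxaborolane
Conditions: B2pin2, Pd(dppf)Cl2 (3 mol %), KOAc, 1,4-dioxane, 90 °C
Reagents that add atoms: bis(pinacolato)diboron, CC1(C)OB(OC1(C)C)B1OC(C)(C)C(C)(C)O1
Why: Miyaura borylation of the aryl bromide; it avoids an ortho-lithiated aryl silyl ether, which could suffer silyl migration from oxygen to carbon, and gives a boronic ester that can be purified free of halide.

**Step 5**
Reactants: 8 resorcinol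
Product: 9 1,3-bis(methoxymethoxy)benzene
Conditions: NaH, MOMCl, DMF, 0 °C → rt
Reagents that add atoms: chloromethyl methyl ether (MOMCl), COCCl
Why: O-alkylation of the bis-phenoxide; the two MOM ethers later serve as directing groups for both ring metalations.

**Step 6**
Reactants: 9 1,3-bis(methoxymethoxy)benzene; 2 prenyl bromide
Product: 11 1,3-bis(methoxymethoxy)-2-(3-methylbut-2-en-1-yl)benzene, via aryllithium 10 (not isolated)
Conditions: n-BuLi, TMEDA, THF, 0 °C; then 2, −78 °C → rt
Reagents that add atoms: none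
Why: Directed ortho-metalation at the position flanked by both OMOM groups, followed by SN2 allylation of the aryllithium at the primary carbon of the allylic bromide.

**Step 7**
Reactants: 11 1,3-bis(methoxymethoxy)-2-(3-methylbut-2-en-1-yl)benzene
Product: 13 4-[2,6-bis(methoxymethoxy)phenyl]-2-methylbutan-2-ol, via organomercury acetate 12 (not isolated)
Conditions: Hg(OAc)2, THF/H2O, rt; then NaBH4, aq. NaOH, 0 °C
Reagents that add atoms: water, O
Why: Oxymercuration–demercuration; Markovnikov hydration of the trisubstituted alkene places the hydroxyl on the tertiary carbon, and the acetals tolerate the weakly acidic medium.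

**Step 8**
Reactants: 13 4-[2,6-bis(methoxymethoxy)phenyl]-2-methylbutan-2-ol
Product: 14 {[4-[2,6-bis(methoxymethoxy)phenyl]-2-methylbutan-2-yl]oxy}triethylsilane
Conditions: TESCl, imidazole, DMAP (cat.), DMF, rt → 40 °C
Reagents that add atoms: chlorotriethylsilane (TESCl), CC[Si](Cl)(CC)CC
Why: Silylation of the tertiary alcohol, so that no acidic O–H meets the organolithium reagents or the boronate complex of step 12.

**Step 9**
Reactants: 14 {[4-[2,6-bis(methoxymethoxy)phenyl]-2-methylbutan-2-yl]oxy}triethylsilane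
Product: 17 2,4-bis(methoxymethoxy)-3-[3-methyl-3-(triethylsilyloxy)butyl]phenol, via aryllithium 15 (not isolated), via lithium aryltrimethoxyborate 16 (not isolated)
Conditions: n-BuLi, TMEDA, THF, 0 °C; B(OMe)3, −78 °C → rt; then H2O2 (30 %), aq. NaOH, 0 °C
Reagents that add atoms: hydrogen peroxide, OO
Why: Directed ortho-metalation next to an OMOM group (ring lithiation is expected to win over benzylic deprotonation in such 2-alkylresorcinol bis-acetals), borate trapping and oxidative 1,2-shift from boron to oxygen place the hydroxyl on the future C4a.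

**Step 10**
Reactants: 17 2,4-bis(methoxymethoxy)-3-[3-methyl-3-(triethylsilyloxy)butyl]phenol
Product: 18 2,4-bis(methoxymethoxy)-3-[3-methyl-3-(triethylsilyloxy)butyl]phenyl trifluoromethanesulfonate
Conditions: PhNTf2, Cs2CO3, DMF, rt
Reagents that add atoms: N-phenylbis(trifluoromethanesulfonimide) (PhNTf2), O=S(=O)(N(c1ccccc1)S(=O)(=O)C(F)(F)F)C(F)(F)F
Why: O-sulfonylation of the phenoxide with a mild triflating agent; the neighbouring oxygen carries an acetal, so the position of the triflate is fixed.

**Step 11**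
Reactants: 19 tetravinylstannane
Product: 20 vinyllithium
Conditions: n-BuLi, pentane, rt; precipitate washed with pentane and dissolved in THF
Reagents that add atoms: n-butyllithium, [Li]CCCC
Why: Tin–lithium exchange gives halide-free vinyllithium, which matters because halide ions slow the cationic palladium pathway of step 12.

**Step 12**
Reactants: 7 ring B boronic ester; 20 vinyllithium; 18 ring A triflate
Product: 22 2-[(1R)-1-[2,4-bis(tert-butyldimethylsilyloxy)-5-(2-methylbut-3-en-2-yl)phenyl]-2-{2,4-bis(methoxymethoxy)-3-[3-methyl-3-(triethylsilyloxy)butyl]phenyl}ethyl]-4,4,5,5-tetramethyl-1,3,2-dioxaborolane, via lithium vinylboronate 21 (not isolated)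
Conditions: 7 (1.2 equiv), 20 (1.2 equiv), THF, 0 °C → rt; then 18 (1.0 equiv), Pd(OAc)2 (2 mol %), (Sp,Sp)-1,1'-bis(diphenylphosphino)-2,2'-bis[(R)-α-(dimethylamino)benzyl]ferrocene (2.4 mol %), THF, 60 °C
Reagents that add atoms: none
Why: Vinyllithium adds to boron of 7 to give the four-coordinate boronate 21, and oxidative addition of triflate 18 to zerovalent palladium gives a cationic divalent arylpalladium that binds the vinyl group of 21. Binding triggers a 1,2-metallate shift in which ring B moves from boron to the internal carbon anti to palladium (C3–C1' bond), and reductive elimination from the resulting alkyl(aryl)palladium joins the terminal carbon to ring A (C4–C4a bond), leaving the C–B bond at C3. The closest known reaction type is the palladium-catalysed enantioselective conjunctive cross-coupling of vinylboron ate complexes with aryl triflates; no ring is closed. The new stereocentre C3 is controlled by the chiral ferrocenyl bisphosphine, which selects the face of the bound alkene, the anti relationship of metal and migrating aryl group turning that choice into the R configuration. The step needs the metallate shift to outrun direct transmetalation (Suzuki-type coupling), β-hydride elimination and Heck-type insertion into the 1,1-dimethylallyl vinyl group. This is secured by the chelating wide-bite-angle bisphosphine, by the non-coordinating triflate and halide-free vinyllithium that keep palladium cationic, and by the much higher nucleophilicity of the anionic vinylboronate compared with the hindered neutral alkene.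

**Step 13**
Reactants: 22 (R)-1,2-diarylethyl boronic ester
Product: 25 (2R)-2-[2,4-bis(tert-butyldimethylsilyloxy)-5-(2-methylbut-3-en-2-yl)phenyl]-3-{2,4-bis(methoxymethoxy)-3-[3-methyl-3-(triethylsilyloxy)butyl]phenyl}propan-1-ol, via chloromethyl boronate complex 23 (not isolated), via homologated boronic ester 24 (not isolated)
Conditions: BrCH2Cl (3 equiv), n-BuLi (2.5 equiv), THF, −78 °C → rt; then H2O2 (30 %), pH 7 phosphate buffer, 0 °C → rt
Reagents that add atoms: bromochloromethane, ClCBr; hydrogen peroxide, OO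
Why: Matteson homologation; chloromethyllithium formed in the flask adds to boron, the benzylic carbon C3 migrates with retention as chloride leaves, and buffered oxidation of the primary boronic ester gives the C2 alcohol without exposing the aryl silyl ethers to hydroxide.

**Step 14**
Reactants: 25 (2R)-primary alcohol
Product: 26 4-[(2R)-2-[2,4-bis(tert-butyldimethylsilyloxy)-5-(2-methylbut-3-en-2-yl)phenyl]-3-hydroxypropyl]-2-(3-hydroxy-3-methylbutyl)benzene-1,3-diol
Conditions: HCl (1 M), MeOH/THF, rt
Reagents that add atoms: none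
Why: Acid-catalysed acetal exchange with methanol removes both MOM groups and the triethylsilyl ether, while aryl silyl ethers are much more stable to acid than to base or fluoride and ionisation of the tertiary alcohol should be slow in dilute acid at room temperature.

**Step 15**
Reactants: 26 tetraol
Product: 27 (3R)-3-[2,4-bis(tert-butyldimethylsilyloxy)-5-(2-methylbut-3-en-2-yl)phenyl]-8-(3-hydroxy-3-methylbutyl)-3,4-dihydro-2H-chromen-7-ol
Conditions: PPh3, DIAD, THF (0.01 M), 0 °C → rt
Reagents that add atoms: none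
Why: Mitsunobu etherification; the activated primary carbon C2 is attacked 6-exo-tet by the C8a hydroxyl, the only phenol that can reach it (ring B oxygens are silylated, the C7 hydroxyl is out of reach, the tertiary alcohol is inert), and C3 is not involved.

**Step 16**
Reactants: 27 bis-silyl isoflavan
Product: 28 (3R)-3-[2,4-dihydroxy-5-(2-methylbut-3-en-2-yl)phenyl]-8-(3-hydroxy-3-methylbutyl)-3,4-dihydro-2H-chromen-7-ol
Conditions: Bu4NF, AcOH, THF, 0 °C → rt, argon
Reagents that add atoms: none
Why: Fluoride cleavage of the two aryl silyl ethers under buffered, non-acidic conditions that leave the tertiary alcohol, the 1,1-dimethylallyl group and C3 untouched.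

**Compound list**

1 | 4-bromoresorcinol (4-bromobenzene-1,3-diol) | Oc1ccc(Br)c(O)c1 | starting material
2 | prenyl bromide (1-bromo-3-methylbut-2-ene) | CC(C)=CCBr | starting material
3 | 2-bromo-5-[(3-methylbut-2-en-1-yl)oxy]phenol | CC(C)=CCOc1ccc(Br)c(O)c1 | intermediate
4 | 4-bromo-3-hydroxy-6-(2-methylbut-3-en-2-yl)cyclohexa-2,4-dien-1-one (ortho-dienone, not isolated) | O=C1C=C(O)C(Br)=CC1C(C)(C)C=C | intermediate
5 | 4-bromo-6-(2-methylbut-3-en-2-yl)benzene-1,3-diol | C=CC(C)(C)c1cc(Br)c(O)cc1O | intermediate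
6 | 1-bromo-2,4-bis(tert-butyldimethylsilyloxy)-5-(2-methylbut-3-en-2-yl)benzene | C=CC(C)(C)c1cc(Br)c(O[Si](C)(C)C(C)(C)C)cc1O[Si](C)(C)C(C)(C)C | intermediate
7 | 2-[2,4-bis(tert-butyldimethylsilyloxy)-5-(2-methylbut-3-en-2-yl)phenyl]-4,4,5,5-tetramethyl-1,3,2-dioxaborolane (ring B boronic ester) | C=CC(C)(C)c1cc(B2OC(C)(C)C(C)(C)O2)c(O[Si](C)(C)C(C)(C)C)cc1O[Si](C)(C)C(C)(C)C | intermediate
8 | resorcinol | Oc1cccc(O)c1 | starting material
9 | 1,3-bis(methoxymethoxy)benzene | COCOc1cccc(OCOC)c1 | intermediate
10 | 2-lithio-1,3-bis(methoxymethoxy)benzene (not isolated) | [Li]c1c(OCOC)cccc1OCOC | intermediate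
11 | 1,3-bis(methoxymethoxy)-2-(3-methylbut-2-en-1-yl)benzene | COCOc1cccc(OCOC)c1CC=C(C)C | intermediate
12 | [1-[2,6-bis(methoxymethoxy)phenyl]-3-hydroxy-3-methylbutan-2-yl]mercury acetate (not isolated) | COCOc1cccc(OCOC)c1CC([Hg]OC(C)=O)C(C)(C)O | intermediate
13 | 4-[2,6-bis(methoxymethoxy)phenyl]-2-methylbutan-2-ol | COCOc1cccc(OCOC)c1CCC(C)(C)O | intermediate
14 | {[4-[2,6-bis(methoxymethoxy)phenyl]-2-methylbutan-2-yl]oxy}triethylsilane | COCOc1cccc(OCOC)c1CCC(C)(C)O[Si](CC)(CC)CC | intermediate
15 | 2,4-bis(methoxymethoxy)-3-[3-methyl-3-(triethylsilyloxy)butyl]phenyllithium (not isolated) | [Li]c1ccc(OCOC)c(CCC(C)(C)O[Si](CC)(CC)CC)c1OCOC | intermediate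
16 | lithium {2,4-bis(methoxymethoxy)-3-[3-methyl-3-(triethylsilyloxy)butyl]phenyl}trimethoxyborate (not isolated) | [Li+].CO[B-](OC)(OC)c1ccc(OCOC)c(CCC(C)(C)O[Si](CC)(CC)CC)c1OCOC | intermediate
17 | 2,4-bis(methoxymethoxy)-3-[3-methyl-3-(triethylsilyloxy)butyl]phenol | Oc1ccc(OCOC)c(CCC(C)(C)O[Si](CC)(CC)CC)c1OCOC | intermediate
18 | 2,4-bis(methoxymethoxy)-3-[3-methyl-3-(triethylsilyloxy)butyl]phenyl trifluoromethanesulfonate (ring A triflate) | O=S(=O)(Oc1ccc(OCOC)c(CCC(C)(C)O[Si](CC)(CC)CC)c1OCOC)C(F)(F)F | intermediate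
19 | tetravinylstannane | C=C[Sn](C=C)(C=C)C=C | starting material
20 | vinyllithium | [Li]C=C | intermediate
21 | lithium vinylboronate of 7 (ate complex, not isolated) | [Li+].C=C[B-]1(OC(C)(C)C(C)(C)O1)c1cc(C(C)(C)C=C)c(O[Si](C)(C)C(C)(C)C)cc1O[Si](C)(C)C(C)(C)C | intermediate
22 | 2-[(1R)-1-[2,4-bis(tert-butyldimethylsilyloxy)-5-(2-methylbut-3-en-2-yl)phenyl]-2-{2,4-bis(methoxymethoxy)-3-[3-methyl-3-(triethylsilyloxy)butyl]phenyl}ethyl]-4,4,5,5-tetramethyl-1,3,2-dioxaborolane | C=CC(C)(C)c1cc([C@@H](Cc2ccc(OCOC)c(CCC(C)(C)O[Si](CC)(CC)CC)c2OCOC)B2OC(C)(C)C(C)(C)O2)c(O[Si](C)(C)C(C)(C)C)cc1O[Si](C)(C)C(C)(C)C | intermediate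
23 | lithium (chloromethyl)boronate complex of 22 (R at C3, not isolated) | [Li+].C=CC(C)(C)c1cc([C@@H](Cc2ccc(OCOC)c(CCC(C)(C)O[Si](CC)(CC)CC)c2OCOC)[B-]2(CCl)OC(C)(C)C(C)(C)O2)c(O[Si](C)(C)C(C)(C)C)cc1O[Si](C)(C)C(C)(C)C | intermediate
24 | 2-[(2R)-2-[2,4-bis(tert-butyldimethylsilyloxy)-5-(2-methylbut-3-en-2-yl)phenyl]-3-{2,4-bis(methoxymethoxy)-3-[3-methyl-3-(triethylsilyloxy)butyl]phenyl}propyl]-4,4,5,5-tetramethyl-1,3,2-dioxaborolane (not isolated) | C=CC(C)(C)c1cc([C@@H](Cc2ccc(OCOC)c(CCC(C)(C)O[Si](CC)(CC)CC)c2OCOC)CB2OC(C)(C)C(C)(C)O2)c(O[Si](C)(C)C(C)(C)C)cc1O[Si](C)(C)C(C)(C)C | intermediate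
25 | (2R)-2-[2,4-bis(tert-butyldimethylsilyloxy)-5-(2-methylbut-3-en-2-yl)phenyl]-3-{2,4-bis(methoxymethoxy)-3-[3-methyl-3-(triethylsilyloxy)butyl]phenyl}propan-1-ol | C=CC(C)(C)c1cc([C@@H](Cc2ccc(OCOC)c(CCC(C)(C)O[Si](CC)(CC)CC)c2OCOC)CO)c(O[Si](C)(C)C(C)(C)C)cc1O[Si](C)(C)C(C)(C)C | intermediate
26 | 4-[(2R)-2-[2,4-bis(tert-butyldimethylsilyloxy)-5-(2-methylbut-3-en-2-yl)phenyl]-3-hydroxypropyl]-2-(3-hydroxy-3-methylbutyl)benzene-1,3-diol | C=CC(C)(C)c1cc([C@@H](Cc2ccc(O)c(CCC(C)(C)O)c2O)CO)c(O[Si](C)(C)C(C)(C)C)cc1O[Si](C)(C)C(C)(C)C | intermediate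
27 | (3R)-3-[2,4-bis(tert-butyldimethylsilyloxy)-5-(2-methylbut-3-en-2-yl)phenyl]-8-(3-hydroxy-3-methylbutyl)-3,4-dihydro-2H-chromen-7-ol | C=CC(C)(C)c1cc([C@@H]2COc3c(ccc(O)c3CCC(C)(C)O)C2)c(O[Si](C)(C)C(C)(C)C)cc1O[Si](C)(C)C(C)(C)C | intermediate
28 | (3R)-3-[2,4-dihydroxy-5-(2-methylbut-3-en-2-yl)phenyl]-8-(3-hydroxy-3-methylbutyl)-3,4-dihydro-2H-chromen-7-ol (CNP0420388.1) | C=CC(C)(C)c1cc([C@@H]2COc3c(ccc(O)c3CCC(C)(C)O)C2)c(O)cc1O | target

**Step count and risks**

Total: 16 steps. Longest linear sequence: 11 steps (resorcinol 8 to 28 through steps 5–10 and 12–16).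

Steps most likely to fail:

1. Step 12. Oxidative addition of the electron-rich, ortho-oxygenated triflate may be slow, so that the boronate complex is diverted into direct aryl or vinyl transfer or protodeboronation. Facial selectivity may also be eroded by the two ortho-substituted aryl partners. The fallback sets out from 14 (and uses 7) and returns at 22. Aryllithium 15, made from 14 as in step 9, would be opened onto ethylene oxide (THF, −78 °C → rt) to give 2-{2,4-bis(methoxymethoxy)-3-[3-methyl-3-(triethylsilyloxy)butyl]phenyl}ethanol F1. Acylation with N,N-diisopropylcarbamoyl chloride (NaH, THF) would give the N,N-diisopropylcarbamate F2. Deprotonation with s-BuLi and (−)-sparteine (Et2O, −78 °C) should give the configurationally stable (S)-α-lithio carbamate F3. This would be trapped with boronic ester 7 as the boronate complex F4, and warming with MgBr2·OEt2 should bring about a stereospecific 1,2-shift of ring B with loss of the carbamate to give 22. The C4–C4a bond then comes from the epoxide opening and C3 from reagent-controlled lithiation–borylation.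

2. Step 2. At the temperature needed, the prenyl ether may fragment to the phenol, the 1,1-dimethylallyl group may isomerise by the abnormal Claisen pathway, or the neighbouring hydroxyl may add to the new alkene. The fallback sets out from 1 and returns at 6, building the quaternary carbon by cross-coupling instead of a sigmatropic shift. Bromination of 1 (NBS, MeCN, 0 °C) would give 4,6-dibromobenzene-1,3-diol F5, and silylation (TBSCl, imidazole, DMF) the bis-silyl ether 1,5-dibromo-2,4-bis(tert-butyldimethylsilyloxy)benzene F6. Mono α-arylation of the lithium enolate of methyl isobutyrate at one of the two equivalent C–Br bonds (LiNCy2, Pd(dba)2, P(t-Bu)3, toluene, rt, excess F6) should give methyl 2-[5-bromo-2,4-bis(tert-butyldimethylsilyloxy)phenyl]-2-methylpropanoate F7. Reduction with DIBAL-H (CH2Cl2, −78 °C) would give 2-[5-bromo-2,4-bis(tert-butyldimethylsilyloxy)phenyl]-2-methylpropanal F8, and Wittig methylenation (Ph3P=CH2, THF) would give 6.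

3. Step 14. Once the triethylsilyl group is lost, the tertiary alcohol may ionise in acid and be captured by a flanking phenol (2,2-dimethylchroman formation) or eliminate, and an aryl silyl ether may be partly lost. The fallback sets out from 25 and returns at 28 without protic acid. TMSOTf and 2,2'-bipyridyl (CH2Cl2, 0 °C) should convert the two aryl MOM ethers into aryl trimethylsilyl ethers and silylate the primary alcohol, giving the tris(trimethylsilyl) compound F9. Aqueous work-up would hydrolyse the three trimethylsilyl ethers to the diol-diphenol with the tertiary triethylsilyl ether intact, 4-[(2R)-2-[2,4-bis(tert-butyldimethylsilyloxy)-5-(2-methylbut-3-en-2-yl)phenyl]-3-hydroxypropyl]-2-[3-methyl-3-(triethylsilyloxy)butyl]benzene-1,3-diol F10. Mitsunobu closure (PPh3, DIAD, THF) would give the triethylsilyl-protected isoflavan F11, and excess Bu4NF (THF, rt → 40 °C) would remove all three silyl groups to give 28.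

**Further compounds**

F1 | step 12 | 2-{2,4-bis(methoxymethoxy)-3-[3-methyl-3-(triethylsilyloxy)butyl]phenyl}ethanol | OCCc1ccc(OCOC)c(CCC(C)(C)O[Si](CC)(CC)CC)c1OCOC
F2 | step 12 | 2-{2,4-bis(methoxymethoxy)-3-[3-methyl-3-(triethylsilyloxy)butyl]phenyl}ethyl N,N-diisopropylcarbamate | CC(C)N(C(C)C)C(=O)OCCc1ccc(OCOC)c(CCC(C)(C)O[Si](CC)(CC)CC)c1OCOC
F3 | step 12 | (S)-α-lithio carbamate of F2 (sparteine complex, not isolated) | [Li][C@H](OC(=O)N(C(C)C)C(C)C)Cc1ccc(OCOC)c(CCC(C)(C)O[Si](CC)(CC)CC)c1OCOC
F4 | step 12 | lithium boronate complex of F3 and 7 (not isolated) | [Li+].C=CC(C)(C)c1cc([B-]2(OC(C)(C)C(C)(C)O2)[C@H](OC(=O)N(C(C)C)C(C)C)Cc2ccc(OCOC)c(CCC(C)(C)O[Si](CC)(CC)CC)c2OCOC)c(O[Si](C)(C)C(C)(C)C)cc1O[Si](C)(C)C(C)(C)C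
F5 | step 2 | 4,6-dibromobenzene-1,3-diol | Oc1cc(O)c(Br)cc1Br
F6 | step 2 | 1,5-dibromo-2,4-bis(tert-butyldimethylsilyloxy)benzene | CC(C)(C)[Si](C)(C)Oc1cc(O[Si](C)(C)C(C)(C)C)c(Br)cc1Br
F7 | step 2 | methyl 2-[5-bromo-2,4-bis(tert-butyldimethylsilyloxy)phenyl]-2-methylpropanoate | COC(=O)C(C)(C)c1cc(Br)c(O[Si](C)(C)C(C)(C)C)cc1O[Si](C)(C)C(C)(C)C
F8 | step 2 | 2-[5-bromo-2,4-bis(tert-butyldimethylsilyloxy)phenyl]-2-methylpropanal | O=CC(C)(C)c1cc(Br)c(O[Si](C)(C)C(C)(C)C)cc1O[Si](C)(C)C(C)(C)C
F9 | step 14 | tris(trimethylsilyl) ether from 25 (both ring A oxygens and the primary oxygen silylated, not isolated) | C=CC(C)(C)c1cc([C@@H](Cc2ccc(O[Si](C)(C)C)c(CCC(C)(C)O[Si](CC)(CC)CC)c2O[Si](C)(C)C)CO[Si](C)(C)C)c(O[Si](C)(C)C(C)(C)C)cc1O[Si](C)(C)C(C)(C)C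
F10 | step 14 | 4-[(2R)-2-[2,4-bis(tert-butyldimethylsilyloxy)-5-(2-methylbut-3-en-2-yl)phenyl]-3-hydroxypropyl]-2-[3-methyl-3-(triethylsilyloxy)butyl]benzene-1,3-diol | C=CC(C)(C)c1cc([C@@H](Cc2ccc(O)c(CCC(C)(C)O[Si](CC)(CC)CC)c2O)CO)c(O[Si](C)(C)C(C)(C)C)cc1O[Si](C)(C)C(C)(C)C
F11 | step 14 | (3R)-3-[2,4-bis(tert-butyldimethylsilyloxy)-5-(2-methylbut-3-en-2-yl)phenyl]-8-[3-methyl-3-(triethylsilyloxy)butyl]-3,4-dihydro-2H-chromen-7-ol | C=CC(C)(C)c1cc([C@@H]2COc3c(ccc(O)c3CCC(C)(C)O[Si](CC)(CC)CC)C2)c(O[Si](C)(C)C(C)(C)C)cc1O[Si](C)(C)C(C)(C)C
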